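## Retrosynthetic overview

1. Cleave the C1 acyl ester (Yamaguchi) to a hydroxy-acid core and (2E,4S)-2,4-dimethyloct-2-enoic acid. The acid comes from (S)-2-methylhexanal by HWE, and the aldehyde from an ene-reductase reduction of the (E)-enal.
2. The C7 α-methylene aldehyde comes from C7–CH2CHO, then C7-allyl, by kinetic enolate alkylation of the ring-A enone anti to the C5-methyl.
3. The C1 (R)-alcohol comes from ketoreductase (KRED) reduction of an ene-dione, itself made by γ-oxidation of the enone. The C4 acid comes from anti-to-methyl hydroboration of an exocyclic methylene at C4.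
4. Both rings come from 2-methylcyclohexane-1,3-dione and MVK. A Michael addition gives the triketone, then a proline-catalysed aldol (Robinson annulation) closes ring A and sets the quaternary C5 first.

**Conventions and assumptions**
- Positions use the target's eremophilane-type numbering: ring A = C5–C10, ring B = C1–C5 and C10, C14 = angular CH3, C15 = C4 substituent carbon.
- "Up/down" refers to a drawing with ring A on the left, ring B on the right, C10 at top and C5 at bottom. In the target, C5–CH3, C4–CO2H and C1–O are down; the C7 substituent is up.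
- Assumption: a commercial KRED panel contains a variant that reduces the C1 ketone of 12 chemoselectively and gives the C1 alcohol down. A commercial ene-reductase panel likewise contains an enzyme that delivers the (S)-aldehyde from (E)-enal 21.

---

## Route

**Step 1**
Reactants: 1 2-methylcyclohexane-1,3-dione; 2 methyl vinyl ketone
Product: 3 2-methyl-2-(3-oxobutyl)cyclohexane-1,3-dione
Conditions: H2O, 70 °C
Reagents that add atoms: none
Why: Michael addition of the dione enol to MVK; the quaternary carbon is prochiral, so no stereocenter is formed yet.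

**Step 2**
Reactants: 3
Product: 4 (S)-Wieland–Miescher ketone, (8aS)-8a-methyl-3,4,8,8a-tetrahydronaphthalene-1,6(2H,7H)-dione
Conditions: (S)-proline (35 mol%), DMSO, rt; then TsOH (cat.), PhMe, 80 °C; recrystallise
Reagents that add atoms: none
Why: Proline-catalysed intramolecular aldol (Robinson annulation) through an enamine of the methyl ketone desymmetrises the two enantiotopic ring C=O groups and sets quaternary C5; acid dehydration gives the C9=C10 enone. Recrystallisation upgrades ee (assumed to reach at least 98%).

**Step 3**
Reactants: 4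
Product: 5 (8aR)-8a-methyl-1-methylidene-1,2,3,4,8,8a-hexahydronaphthalen-6(7H)-one (enone with C4=CH2)
Conditions: Ph3P+CH3 Br–, KOtBu, THF, 0 °C → rt
Reagents that add atoms: methylenetriphenylphosphorane, C=P(c1ccccc1)(c1ccccc1)c1ccccc1
Why: Wittig methylenation occurs at the more electrophilic, non-conjugated C4 ketone and leaves the deactivated enone C=O alone; no new stereocenter.

**Step 4**
Reactants: 5
Product: 6 allylic alcohol at C8 (C9=C10 retained, C4=CH2 retained; C8 epimer mixture; C5 unchanged)
Conditions: NaBH4, CeCl3·7H2O, MeOH, −20 °C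
Reagents that add atoms: none
Why: Luche 1,2-reduction masks the enone carbonyl so that borane does not reduce it in Step 5; the C8 configuration is irrelevant because it is re-oxidised in Step 6.

**Step 5**
Reactants: 6
Product: 7 diol: C8 allylic alcohol plus C15 primary alcohol (4S,5R; CH2OH down, cis to C5-CH3)
Conditions: 9-BBN (2.5 equiv), THF, 0 → 50 °C; then NaOH, H2O2, 0 °C → rt
Reagents that add atoms: hydrogen peroxide, OO (supplies the C15 oxygen)
Why: Hydroboration–oxidation; 9-BBN selectively attacks the exocyclic 1,1-disubstituted alkene and delivers H to C4 from the face anti to the axial angular methyl, so CH2OH ends up cis to CH3, which sets C4.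

**Step 6**
Reactants: 7
Product: 8 hydroxy-enone: C8=O, C9=C10, C15 primary alcohol (4S,5R)
Conditions: activated MnO2, CH2Cl2, rt
Reagents that add atoms: none
Why: MnO2 oxidises only the allylic secondary alcohol (both C8 epimers) and regenerates the ring-A enone; the unactivated primary alcohol is untouched.

**Step 7**
Reactants: 8
Product: 9 C4-carbaldehyde (enone retained; 4S,5R)
Conditions: Dess–Martin periodinane, NaHCO3, CH2Cl2, 0 °C → rt
Reagents that add atoms: none
Why: Neutral, buffered oxidation avoids epimerisation of the C4 stereocenter; the aldehyde is carried on crude.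

**Step 8**
Reactants: 9
Product: 10 carboxylic acid (C4-CO2H cis to C5-CH3, enone; 4S,5R)
Conditions: NaClO2, NaH2PO4, 2-methyl-2-butene, t-BuOH/H2O, rt
Reagents that add atoms: sodium chlorite, [O-]Cl=O (oxygen source)
Why: Pinnick oxidation; the alkene scavenger protects the enone from chlorination and the C4 configuration is unchanged.

**Step 9**
Reactants: 10
Product: 11 tert-butyl ester (C4-CO2tBu; 4S,5R)
Conditions: tBuOC(=NH)CCl3, BF3·OEt2 (cat.), CH2Cl2/cyclohexane, rt
Reagents that add atoms: tert-butyl 2,2,2-trichloroacetimidate, CC(C)(C)OC(=N)C(Cl)(Cl)Cl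
Why: Acid-catalysed tBu transfer works on this hindered acid; the tBu ester survives LDA in Step 13 and is later removed with TFA without touching the C1 ester.

**Step 10**
Reactants: 11
Product: 12 ene-dione: C1=O, C8=O, C9=C10, C4-CO2tBu (4S,5R)
Conditions: Mn(OAc)3·2H2O (10 mol%), t-BuOOH, 3 Å MS, EtOAc, rt
Reagents that add atoms: tert-butyl hydroperoxide, CC(C)(C)OO (oxygen source)
Why: Mn(III)/TBHP γ-oxidation of the enone oxidises the only γ-CH2 (C1) to a ketone (allylic C–H oxidation); no new stereocenter.

**Step 11**
Reactants: 12
Product: 13 tert-butyl (1R,4S,5R)-1-hydroxy-8-oxo-enone, with C1-OH down (cis to C5-CH3)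
Conditions: KRED (NADPH-dependent ketoreductase, panel-selected), NADP+ (cat.), D-glucose, GDH, KPi pH 7.0, 10% DMSO, 30 °C
Reagents that add atoms: none
Why: Enzymatic ketone reduction (alcohol dehydrogenase, EC 1.1.1.–); hydride from NADPH reaches C1 from the face anti to the axial C5-methyl, which sets C1 as (R) with OH cis to CH3, and the selected variant is chemoselective for C1 over the C8 enone carbonyl.

**Step 12**
Reactants: 13
Product: 14 C1-OTBS ether (1R,4S,5R)
Conditions: TBSOTf, 2,6-lutidine, CH2Cl2, −78 → 0 °C
Reagents that add atoms: tert-butyldimethylsilyl triflate, CC(C)(C)[Si](C)(C)OS(=O)(=O)C(F)(F)F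
Why: The hindered axial allylic alcohol needs the silyl triflate; protecting it prevents alkoxide interference with the enolate step; configuration retained.

**Step 13**
Reactants: 14
Product: 15 C7-allyl enone (7R by CIP; allyl up, trans to C5-CH3; 1R,4S,5R)
Conditions: LDA, THF, −78 °C; then allyl bromide, DMPU, −78 → −20 °C
Reagents that add atoms: allyl bromide, C=CCBr
Why: Kinetic deprotonation at the only α′ position (C7) and enolate alkylation from the face anti to the axial C5-methyl set C7 with the allyl group equatorial (up), which is also the thermodynamic epimer.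

**Step 14**
Reactants: 15
Product: 16 C1 free alcohol (7R,1R,4S,5R)
Conditions: HF·pyridine, pyridine/THF, rt
Reagents that add atoms: none
Why: Fluoride-mediated desilylation frees the C1-OH while the tBu ester, enone and allyl group are untouched; no stereocenter is affected.

**Step 15**
Reactants: 17 butanal; 18 triethyl 2-phosphonopropionate
Product: 19 ethyl (E)-2-methylhex-2-enoate
Conditions: NaH, THF, 0 °C → rt
Reagents that add atoms: none
Why: Horner–Wadsworth–Emmons olefination gives the (E)-trisubstituted enoate selectively.

**Step 16**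
Reactants: 19
Product: 20 (E)-2-methylhex-2-en-1-ol
Conditions: DIBAL-H (2.2 equiv), CH2Cl2, −78 °C
Reagents that add atoms: none
Why: Ester-to-allylic-alcohol reduction with retention of alkene geometry.

**Step 17**
Reactants: 20
Product: 21 (E)-2-methylhex-2-enal
Conditions: MnO2, CH2Cl2, rt
Reagents that add atoms: none
Why: Chemoselective allylic alcohol oxidation gives the α-methyl enal substrate for the ene-reductase.

**Step 18**
Reactants: 21
Product: 22 (S)-2-methylhexanal
Conditions: ene-reductase (Old Yellow Enzyme family), NADP+ (cat.), D-glucose, GDH, KPi pH 7, 30 °C, hexane overlay; extract and use at once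
Reagents that add atoms: none
Why: Ene-reductase (EC 1.6.99.1-type flavoenzyme) delivers hydride to the β-carbon and a proton to the α-carbon enantioselectively, creating the side-chain stereocenter; immediate extraction and use avoid α-racemisation.

**Step 19**
Reactants: 22; 18 triethyl 2-phosphonopropionate
Product: 23 ethyl (2E,4S)-2,4-dimethyloct-2-enoate
Conditions: LiCl, i-Pr2NEt, MeCN, rt
Reagents that add atoms: none
Why: Mild Masamune–Roush HWE conditions avoid epimerising the α-branched aldehyde and give the (E)-enoate; the C4′ centre is untouched.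

**Step 20**
Reactants: 23
Product: 24 (2E,4S)-2,4-dimethyloct-2-enoic acid
Conditions: LiOH, THF/MeOH/H2O, 60 °C
Reagents that add atoms: water/hydroxide, [OH-] (supplies the acid OH oxygen)
Why: Saponification; the γ-stereocenter is non-enolisable and the alkene geometry is retained.

**Step 21**
Reactants: 16 alcohol core; 24 acid
Product: 25 C1 (2E,4S)-2,4-dimethyloct-2-enoate ester, C4-CO2tBu, C7-allyl
Conditions: 2,4,6-Cl3C6H2COCl, Et3N, THF, rt; then 16, DMAP, PhMe, 60 °C
Reagents that add atoms: none
Why: Yamaguchi esterification through the mixed anhydride; DMAP attacks the unhindered aliphatic carbonyl and acylates the axial C1-OH with retention of configuration.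

**Step 22**
Reactants: 25
Product: 26 free C4 carboxylic acid (C7-allyl, C1 ester)
Conditions: TFA, CH2Cl2, 1,3-dimethoxybenzene, 0 °C → rt
Reagents that add atoms: none
Why: The tBu ester ionises under acid and the cation is trapped by the arene scavenger; the hindered C1 enoate ester and the enone survive.

**Step 23**
Reactants: 26
Product: 27 C7–CH2CHO aldehyde
Conditions: OsO4 (3 mol%), NaIO4, 2,6-lutidine, dioxane/H2O, rt
Reagents that add atoms: sodium periodate, [Na+].[O-]I(=O)(=O)=O (oxygen source)
Why: Lemieux–Johnson cleavage attacks the unhindered terminal alkene in preference to the electron-poor enone and enoate double bonds.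

**Step 24**
Reactants: 27
Product: 28 integric acid
Conditions: Me2N+=CH2 I– (Eschenmoser's salt), Et3N, CH2Cl2, rt; then 40 °C
Reagents that add atoms: Eschenmoser's salt, C[N+](C)=C.[I-] (supplies the =CH2)
Why: Mannich aminomethylation of the aldehyde enol and elimination of Me2NH give the α-methylene aldehyde (α-methylenation); any C7 epimerisation relaxes to the equatorial (desired) isomer.

---

## Compound list

1 | 2-methylcyclohexane-1,3-dione | CC1C(=O)CCCC1=O | starting material
2 | methyl vinyl ketone | C=CC(C)=O | starting material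
3 | 2-methyl-2-(3-oxobutyl)cyclohexane-1,3-dione | CC(=O)CCC1(C)C(=O)CCCC1=O | intermediate
4 | (S)-Wieland–Miescher ketone | C1C[C@@]2(C)C(=CC1=O)CCCC2=O | intermediate
5 | (8aR)-8a-methyl-1-methylidene-hexahydronaphthalen-6(7H)-one (C4=CH2 enone) | C1C[C@@]2(C)C(=CC1=O)CCCC2=C | intermediate
6 | C8 allylic alcohol of 5 (C8 epimer mixture) | C1C[C@@]2(C)C(=CC1O)CCCC2=C | intermediate
7 | diol: C8-OH and C15 CH2OH (4S,5R; CH2OH cis to C5-CH3) | C1C[C@@]2(C)C(=CC1O)CCC[C@@H]2CO | intermediate
8 | hydroxy-enone: C8=O, C15 CH2OH | C1C[C@@]2(C)C(=CC1=O)CCC[C@@H]2CO | intermediate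
9 | C4-carbaldehyde enone | C1C[C@@]2(C)C(=CC1=O)CCC[C@@H]2C=O | intermediate
10 | C4-carboxylic acid enone | C1C[C@@]2(C)C(=CC1=O)CCC[C@@H]2C(=O)O | intermediate
11 | tert-butyl ester of 10 | C1C[C@@]2(C)C(=CC1=O)CCC[C@@H]2C(=O)OC(C)(C)C | intermediate
12 | 1,8-ene-dione tert-butyl ester | C1C[C@@]2(C)C(=CC1=O)C(=O)CC[C@@H]2C(=O)OC(C)(C)C | intermediate
13 | (1R,4S,5R)-1-hydroxy-8-oxo-enone tert-butyl ester | C1C[C@@]2(C)C(=CC1=O)[C@H](O)CC[C@@H]2C(=O)OC(C)(C)C | intermediate
14 | C1-OTBS ether of 13 | C1C[C@@]2(C)C(=CC1=O)[C@H](O[Si](C)(C)C(C)(C)C)CC[C@@H]2C(=O)OC(C)(C)C | intermediate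
15 | C7-allyl derivative of 14 | C=CC[C@@H]1C[C@@]2(C)C(=CC1=O)[C@H](O[Si](C)(C)C(C)(C)C)CC[C@@H]2C(=O)OC(C)(C)C | intermediate
16 | C7-allyl, C1-OH, C4-CO2tBu alcohol | C=CC[C@@H]1C[C@@]2(C)C(=CC1=O)[C@H](O)CC[C@@H]2C(=O)OC(C)(C)C | intermediate
17 | butanal | CCCC=O | starting material
18 | triethyl 2-phosphonopropionate | CCOC(=O)C(C)P(=O)(OCC)OCC | starting material
19 | ethyl (E)-2-methylhex-2-enoate | CCC/C=C(\C)C(=O)OCC | intermediate
20 | (E)-2-methylhex-2-en-1-ol | CCC/C=C(\C)CO | intermediate
21 | (E)-2-methylhex-2-enal | CCC/C=C(\C)C=O | intermediate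
22 | (S)-2-methylhexanal | CCCC[C@H](C)C=O | intermediate
23 | ethyl (2E,4S)-2,4-dimethyloct-2-enoate | CCOC(=O)/C(C)=C/[C@@H](C)CCCC | intermediate
24 | (2E,4S)-2,4-dimethyloct-2-enoic acid | OC(=O)/C(C)=C/[C@@H](C)CCCC | intermediate
25 | C1 dienoate ester of 16 | C=CC[C@@H]1C[C@@]2(C)C(=CC1=O)[C@H](OC(=O)/C(C)=C/[C@@H](C)CCCC)CC[C@@H]2C(=O)OC(C)(C)C | intermediate
26 | free acid of 25 | C=CC[C@@H]1C[C@@]2(C)C(=CC1=O)[C@H](OC(=O)/C(C)=C/[C@@H](C)CCCC)CC[C@@H]2C(=O)O | intermediate
27 | C7–CH2CHO aldehyde | O=CC[C@@H]1C[C@@]2(C)C(=CC1=O)[C@H](OC(=O)/C(C)=C/[C@@H](C)CCCC)CC[C@@H]2C(=O)O | intermediate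
28 | integric acid (1R,4S,5R,7S; 4′S) | C=C(C=O)[C@@H]1C[C@@]2(C)C(=CC1=O)[C@H](OC(=O)/C(C)=C/[C@@H](C)CCCC)CC[C@@H]2C(=O)O | target

---

**Total steps:** 24 numbered steps (two of them, 11 and 18, are enzymatic). **Longest linear sequence:** 18 steps (Steps 1–14, then 21–24, from 1).

**Three steps most likely to fail, with fallbacks**

1. **Step 11 (KRED on ene-dione 12).** Chemoselectivity for C1 over C8, or the wrong face, is possible; Step 10 (Mn/TBHP γ-oxidation) is the other weak point in the C1 oxygenation. Fallback: make the thermodynamic TBS dienol ether of enone 10 or 11 and hydroxylate it with DMDO. This gives the C1-OH up (trans to CH3) without any ene-dione. Then invert C1 by intramolecular Mitsunobu lactonisation onto the free C4 acid (bridged 2-oxabicyclo[2.2.2]octanone), and open the lactone with NaOMe/MeOH. Re-protect the acid as the tBu ester and rejoin at Step 12.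
2. **Step 5 (hydroboration setting C4).** The facial selectivity may be lower than predicted. Fallback: go through the enol triflate of the C4 ketone (ring-A carbonyl protected as a ketal) and carry out Pd-catalysed methoxycarbonylation. Hydrogenate the C3=C4 enoate from the face anti to CH3, which puts CO2Me down. Then regenerate the enone and continue from Step 10.
3. **Step 24 (α-methylenation of the γ-keto aldehyde with free CO2H).** The aldehyde may cyclise or the product may oligomerise. Fallback: install the three-carbon unit earlier by Pd-catalysed α′-alkenylation of 14 with CH2=C(Br)CH2OTBS. Then remove the TBS group, oxidise the allylic alcohol with MnO2, and continue to the ester and acid steps.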